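**Retrosynthetic overview**
- Ring C is made last: a Hauser–Kraus-type anionic benzannulation of a tricyclic enone (ring A, ring B, lactone) with a sulfonyl tetronate brings in C11–C14 with OMe and i-Pr in place, gives the 11,14-hydroquinone directly and keeps the C7 ketone.
- The tricyclic enone comes from an achiral 4,4-disubstituted cyclohexa-2,5-dienone acrylate in one pot: a chiral copper hydride reductive Michael cyclization closes the lactone and desymmetrizes the dienone (C5, C10), then lactone enolate alkylation closes ring A (C4).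
- The dienone comes from methyl benzoate: Birch reductive alkylation with 1,3-dibromopropane, ester reduction, acryloylation, bis-allylic oxidation.
- The sulfonyl tetronate comes from ethyl 2-isopropylacetoacetate: bromination/cyclization, O-methylation, sulfenylation, oxidation.
- Ring order: B (from the benzoate ring) → lactone + A (one operation) → C.

Convention: polycyclic intermediates are discussed with the abietane locants of the target (C1–C10 decalin carbons, C18 methyl, C19 lactone carbonyl, C20 lactone CH2, C11–C14 arene carbons).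
The bisphosphine meant in step 5 is the enantiomer that gives the (1S,6R,7S) series shown; the sense is checked in the first run.

**Step 1**
Reactants: 1 methyl benzoate; 2 1,3-dibromopropane
Product: 4 methyl 1-(3-bromopropyl)cyclohexa-2,5-diene-1-carboxylate, via potassium dienolate 3 (not isolated)
Conditions: K (2.3 equiv), NH3 (l)/THF, t-BuOH (1.0 equiv), –78 °C; penta-1,3-diene quench; then 2 (3 equiv), –78 °C to rt
Reagents that add atoms: none
Why: Birch reduction gives the ester-stabilized cyclohexadienyl anion 3 (protonated once at the para carbon by t-BuOH), which is C-alkylated at the ipso carbon by the primary dibromide used in excess (Birch reductive alkylation); no stereocenter is formed.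

**Step 2**
Reactants: 4 methyl 1-(3-bromopropyl)cyclohexa-2,5-diene-1-carboxylate
Product: 5 [1-(3-bromopropyl)cyclohexa-2,5-dien-1-yl]methanol
Conditions: i-Bu2AlH (2.5 equiv), CH2Cl2, –78 to 0 °C; aq. KNaC4H4O6 work-up
Reagents that add atoms: none
Why: i-Bu2AlH reduces the hindered ester to the neopentyl alcohol at low temperature without touching the primary bromide or the skipped diene (ester reduction).

**Step 3**
Reactants: 5 [1-(3-bromopropyl)cyclohexa-2,5-dien-1-yl]methanol; 6 acryloyl chloride
Product: 7 [1-(3-bromopropyl)cyclohexa-2,5-dien-1-yl]methyl prop-2-enoate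
Conditions: Et3N, DMAP (cat.), CH2Cl2, 0 °C
Reagents that add atoms: none
Why: DMAP-catalysed acyl transfer to the primary alcohol installs the three carbons that become C4, C18 and C19 (esterification).

**Step 4**
Reactants: 7 [1-(3-bromopropyl)cyclohexa-2,5-dien-1-yl]methyl prop-2-enoate
Product: 8 [1-(3-bromopropyl)-4-oxocyclohexa-2,5-dien-1-yl]methyl prop-2-enoate
Conditions: Rh2(C6H10NO)4 (dirhodium tetracaprolactamate, 1 mol%), t-BuOOH (5 equiv), K2CO3 (0.5 equiv), CH2Cl2, rt
Reagents that add atoms: tert-butyl hydroperoxide, CC(C)(C)OO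
Why: The doubly allylic CH2 has the weakest C–H bond in 7 and is converted through the mixed peroxide into the cross-conjugated dienone, the quaternary carbon preventing aromatization (catalytic allylic oxidation with t-BuOOH); 8 is achiral with two enantiotopic enone arms.

**Step 5**
Reactants: 8 [1-(3-bromopropyl)-4-oxocyclohexa-2,5-dien-1-yl]methyl prop-2-enoate
Product: 11 (1S,6R,7S)-7-methyl-12-oxatricyclo[5.3.3.0^{1,6}]tridec-2-ene-4,13-dione, via silyl dienol ether lactone 9 (not isolated), via tricyclic silyl dienol ether 10 (not isolated)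
Conditions: Cu(OAc)2 (5 mol%), DTBM-SEGPHOS (5.5 mol%) of the appropriate hand, PhMe2SiH (1.3 equiv), THF, –20 °C, slow addition of 8; then KN(SiMe3)2 (1.6 equiv), DMPU, –78 to 0 °C; then 1 M HCl, 0 °C
Reagents that add atoms: none
Why: Proposed new method: copper hydride conjugate reduction of the unhindered acrylate gives a bisphosphine-bound copper ester enolate that adds through a six-membered transition state (hence cis-fused lactone) to one of the two enantiotopic enone arms, fixing C10 and C5 under ligand control and leaving the ketone masked as silyl dienol ether 9, so that KN(SiMe3)2 enolizes only the lactone and the C4 enolate closes ring A on the bromide from the only face the tether allows, setting the C4 quaternary center before acid unmasks the enone (reductive Michael cyclization then intramolecular enolate alkylation; closest known reaction types: enantioselective copper hydride-catalysed reductive aldol and reductive Michael cyclizations of enoate esters, and copper-catalysed desymmetrizing additions to 4,4-disubstituted cyclohexadienones).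

**Step 6**
Reactants: 12 ethyl 2-acetyl-3-methylbutanoate (ethyl 2-isopropylacetoacetate)
Product: 14 4-hydroxy-3-(propan-2-yl)furan-2(5H)-one, via bromo keto ester 13 (not isolated)
Conditions: Br2 (1.0 equiv), CHCl3, 0 °C to rt, 16 h; then neat, 130 °C
Reagents that add atoms: none
Why: Bromination gives the α-bromo keto ester, HBr isomerizes it to the γ-bromide 13, and on heating the ester oxygen displaces bromide with loss of bromoethane to give the tetronic acid (classical tetronic acid synthesis).

**Step 7**
Reactants: 14 4-hydroxy-3-(propan-2-yl)furan-2(5H)-one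
Product: 15 4-methoxy-3-(propan-2-yl)furan-2(5H)-one
Conditions: Me2SO4, K2CO3, acetone, reflux
Reagents that add atoms: dimethyl sulfate, COS(=O)(=O)OC
Why: The vinylogous acid is methylated at the enolic oxygen by the hard electrophile because C3 is blocked by isopropyl (O-alkylation).

**Step 8**
Reactants: 15 4-methoxy-3-(propan-2-yl)furan-2(5H)-one
Product: 16 4-methoxy-5-(phenylsulfanyl)-3-(propan-2-yl)furan-2(5H)-one (racemic)
Conditions: LiN(i-Pr)2 (1.1 equiv), THF, –78 °C; then PhSSPh, –78 °C; aq. NH4Cl
Reagents that add atoms: diphenyl disulfide, c1ccccc1SSc1ccccc1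
Why: Deprotonation at C5 gives the aromatic 2-oxidofuran anion, which the soft disulfide sulfenylates at C5 (γ-sulfenylation of a butenolide enolate); the new stereocenter is racemic and is lost in step 10.

**Step 9**
Reactants: 16 4-methoxy-5-(phenylsulfanyl)-3-(propan-2-yl)furan-2(5H)-one
Product: 17 4-methoxy-5-(phenylsulfonyl)-3-(propan-2-yl)furan-2(5H)-one (racemic)
Conditions: m-CPBA (2.2 equiv), CH2Cl2, 0 °C to rt
Reagents that add atoms: 3-chloroperoxybenzoic acid, OOC(=O)c1cccc(Cl)c1
Why: The peracid oxidizes the sulfide through the sulfoxide to the sulfone without attacking the push–pull enol ether (sulfide oxidation), as in the preparation of sulfonylphthalide annulation donors.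

**Step 10**
Reactants: 11 (1S,6R,7S)-7-methyl-12-oxatricyclo[5.3.3.0^{1,6}]tridec-2-ene-4,13-dione; 17 4-methoxy-5-(phenylsulfonyl)-3-(propan-2-yl)furan-2(5H)-one
Product: 19 (4S,5R,10R)-11,14-dihydroxy-12-methoxy-7-oxoabieta-8,11,13-trien-19,20-olide (CNP0159814.2), via ene-dione 18 (not isolated)
Conditions: LiOt-Bu (3.2 equiv), THF, –78 °C to rt, Ar; degassed aq. NH4Cl/Na2S2O4 work-up
Reagents that add atoms: none
Why: Proposed new method: the sulfone-stabilized C5 anion of 17 adds to the enone β-carbon C9 anti to the axial lactone CH2, the C8 enolate closes onto the butenolide carbonyl (Dieckmann), the ring oxygen and then phenylsulfinate are expelled, and ene-dione 18 tautomerizes to the hydroquinone with no stereocenter touched, the bridgehead C4 making retro-Michael opening impossible (Hauser–Kraus annulation; closest known reaction type: the same annulation with 3-(phenylsulfonyl)phthalides, here extended to a monocyclic sulfonyl tetronate).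

**Compound list**
1 | methyl benzoate | COC(=O)c1ccccc1 | starting material
2 | 1,3-dibromopropane | BrCCCBr | starting material
3 | potassium (cyclohexa-2,5-dien-1-ylidene)(methoxy)methanolate | COC(=C1C=CCC=C1)[O-].[K+] | intermediate
4 | methyl 1-(3-bromopropyl)cyclohexa-2,5-diene-1-carboxylate | COC(=O)C1(CCCBr)C=CCC=C1 | intermediate
5 | [1-(3-bromopropyl)cyclohexa-2,5-dien-1-yl]methanol | OCC1(CCCBr)C=CCC=C1 | intermediate
6 | acryloyl chloride (prop-2-enoyl chloride) | C=CC(=O)Cl | starting material
7 | [1-(3-bromopropyl)cyclohexa-2,5-dien-1-yl]methyl prop-2-enoate | C=CC(=O)OCC1(CCCBr)C=CCC=C1 | intermediate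
8 | [1-(3-bromopropyl)-4-oxocyclohexa-2,5-dien-1-yl]methyl prop-2-enoate | C=CC(=O)OCC1(CCCBr)C=CC(=O)C=C1 | intermediate
9 | (4aS,8aS)-8a-(3-bromopropyl)-6-{[dimethyl(phenyl)silyl]oxy}-4-methyl-1,4,4a,8a-tetrahydro-3H-isochromen-3-one (cis-fused; C4 epimers) | C2=CC(O[Si](C)(C)c3ccccc3)=C[C@@H]1[C@@]2(CCCBr)COC(=O)C1C | intermediate
10 | (1S,6R,7S)-4-{[dimethyl(phenyl)silyl]oxy}-7-methyl-12-oxatricyclo[5.3.3.0^{1,6}]trideca-2,4-dien-13-one | C2=CC(O[Si](C)(C)c4ccccc4)=C[C@@H]1[C@]23CCC[C@]1(C)C(=O)OC3 | intermediate
11 | (1S,6R,7S)-7-methyl-12-oxatricyclo[5.3.3.0^{1,6}]tridec-2-ene-4,13-dione (abietane locants 4S,5R,10S; C20 β, H-5 α) | O=C1C[C@@H]2[C@@]3(C=C1)CCC[C@]2(C)C(=O)OC3 | intermediate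
12 | ethyl 2-acetyl-3-methylbutanoate | CCOC(=O)C(C(C)C)C(C)=O | starting material
13 | ethyl 4-bromo-3-oxo-2-(propan-2-yl)butanoate | CCOC(=O)C(C(C)C)C(=O)CBr | intermediate
14 | 4-hydroxy-3-(propan-2-yl)furan-2(5H)-one | CC(C)C1=C(O)COC1=O | intermediate
15 | 4-methoxy-3-(propan-2-yl)furan-2(5H)-one | COC1=C(C(C)C)C(=O)OC1 | intermediate
16 | 4-methoxy-5-(phenylsulfanyl)-3-(propan-2-yl)furan-2(5H)-one (racemic) | COC1=C(C(C)C)C(=O)OC1Sc1ccccc1 | intermediate
17 | 4-methoxy-5-(phenylsulfonyl)-3-(propan-2-yl)furan-2(5H)-one (racemic) | COC1=C(C(C)C)C(=O)OC1S(=O)(=O)c1ccccc1 | intermediate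
18 | (4S,5R,10R)-12-methoxy-7,11,14-trioxoabiet-12-en-19,20-olide (C8 and C9 epimers) | COC1=C(C(C)C)C(=O)C2C(=O)C[C@@H]3[C@@]4(C2C1=O)CCC[C@]3(C)C(=O)OC4 | intermediate
19 | (4S,5R,10R)-11,14-dihydroxy-12-methoxy-7-oxoabieta-8,11,13-trien-19,20-olide | COc1c(O)c2c(c(O)c1C(C)C)C(=O)C[C@@H]1[C@]23CCC[C@]1(C)C(=O)OC3 | target

**Totals**
Total step count: 10. Longest linear sequence: 6 (steps 1–5 and 10).

**Steps most likely to fail, with fallbacks**

Step 5. The copper hydride may reduce the dienone instead of the acrylate, the copper enolate may be silylated before it cyclizes, or the enantioselectivity may be low. The fallback sets out from 8 and returns at 11. A chiral amino acid-derived aminophosphine (20 mol%) promotes an enantioselective intramolecular Rauhut–Currier cyclization of the acrylate onto one enone arm, giving the cis-fused α-methylene lactone enone (4aR,8aS)-8a-(3-bromopropyl)-4-methylidene-4a,5-dihydro-1H-isochromene-3,6(4H,8aH)-dione F1. Hydrogenation with RhCl(PPh3)3 and H2 saturates only the exocyclic 1,1-disubstituted alkene, since the ring enone is shielded on both faces by the quaternary carbon, and gives the α-methyl lactone enone (4aS,8aS)-8a-(3-bromopropyl)-4-methyl-4a,5-dihydro-1H-isochromene-3,6(4H,8aH)-dione F2, which carries C18 as CH3. Treatment with LiN(i-Pr)2 (2.3 equiv) in THF/DMPU forms the ketone dienolate and then the lactone enolate; the less stabilized lactone enolate alkylates the bromide first and closes ring A to give 11.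

Step 10. The Michael addition at the neopentyl C9 may be slow, the vinylogous carbonate carbonyl of the tetronate is a weak Dieckmann acceptor, and sulfone 17 may be labile. The fallback sets out from 11 (with 15) and returns at 19. Compound 15 is silylated (TBSOTf, Et3N) to the silyloxyfuran tert-butyl{[4-methoxy-3-(propan-2-yl)furan-2-yl]oxy}dimethylsilane F3. A Lewis acid-promoted vinylogous Mukaiyama–Michael addition to 11 forms the C9–C11 bond and gives, after work-up, the keto butenolide adduct F4 (stereocenters of 11 unchanged; C9 and C11 epimers). LiN(i-Pr)2 then effects Dieckmann closure of the C8 enolate onto the butenolide carbonyl, and acidic work-up dehydrates the product to the 11-deoxy phenol (4S,5R,10R)-14-hydroxy-12-methoxy-7-oxoabieta-8,11,13-trien-19,20-olide F5. Oxidation with (KSO3)2NO at the free para position gives the quinone (4S,5R,10R)-12-methoxy-7,11,14-trioxoabieta-8,12-dien-19,20-olide F6, and Na2S2O4 reduces it to 19.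

Step 4. The peroxy radicals may attack or polymerize the acrylate. The fallback sets out from 5 and returns at 8. Alcohol 5 is acylated with 3-chloropropanoyl chloride to give the masked acrylate [1-(3-bromopropyl)cyclohexa-2,5-dien-1-yl]methyl 3-chloropropanoate F7. The bis-allylic position is oxidized without radicals using CrO3 and 3,5-dimethylpyrazole in CH2Cl2 at –20 °C, giving the dienone [1-(3-bromopropyl)-4-oxocyclohexa-2,5-dien-1-yl]methyl 3-chloropropanoate F8. Et3N then eliminates HCl to unveil the acrylate 8.

**Further compounds**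
F1 | step 5 | (4aR,8aS)-8a-(3-bromopropyl)-4-methylidene-4a,5-dihydro-1H-isochromene-3,6(4H,8aH)-dione | C2=CC(=O)C[C@@H]1[C@@]2(CCCBr)COC(=O)C1=C
F2 | step 5 | (4aS,8aS)-8a-(3-bromopropyl)-4-methyl-4a,5-dihydro-1H-isochromene-3,6(4H,8aH)-dione (C4 epimers) | C2=CC(=O)C[C@@H]1[C@@]2(CCCBr)COC(=O)C1C
F3 | step 10 | tert-butyl{[4-methoxy-3-(propan-2-yl)furan-2-yl]oxy}dimethylsilane | COc1coc(O[Si](C)(C)C(C)(C)C)c1C(C)C
F4 | step 10 | keto butenolide Michael adduct of 11 at C9 (stereocenters of 11 unchanged; C9 and C11 epimers) | COC1=C(C(C)C)C(=O)OC1C2CC(=O)C[C@@H]3[C@]24CCC[C@]3(C)C(=O)OC4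
F5 | step 10 | (4S,5R,10R)-14-hydroxy-12-methoxy-7-oxoabieta-8,11,13-trien-19,20-olide | COc1cc2c(c(O)c1C(C)C)C(=O)C[C@@H]1[C@]23CCC[C@]1(C)C(=O)OC3
F6 | step 10 | (4S,5R,10R)-12-methoxy-7,11,14-trioxoabieta-8,12-dien-19,20-olide | COC1=C(C(C)C)C(=O)C=2C(=O)C[C@@H]3[C@@]4(C=2C1=O)CCC[C@]3(C)C(=O)OC4
F7 | step 4 | [1-(3-bromopropyl)cyclohexa-2,5-dien-1-yl]methyl 3-chloropropanoate | ClCCC(=O)OCC1(CCCBr)C=CCC=C1
F8 | step 4 | [1-(3-bromopropyl)-4-oxocyclohexa-2,5-dien-1-yl]methyl 3-chloropropanoate | ClCCC(=O)OCC1(CCCBr)C=CC(=O)C=C1
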